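## Retrosynthetic overview

1. Lychnopholide 31 ⇐ angeloylation of the C8 alcohol 28.
2. 28 ⇐ bromo aldehyde 26 by intramolecular CrCl2-mediated allylation forming C7–C8; this closes the nine-membered oxacycle (O–C3–C4=C5–C6–C7–C8–C9–C10) last, sets C7 and C8 and turns the butenolide into the α-methylene lactone. Enabling feature: the homoallylic array O8–C8–C7–C11=C13, with C7 shared by the lactone ring and the nine-membered ring, so a C7=C11 butenolide carrying Br on C13 is a latent C7 nucleophile.
3. Lactone ring (as the butenolide of 24) ⇐ ring-closing metathesis of the C6 2-(bromomethyl)acrylate 23; furanone ring ⇐ gold-catalysed cyclisation of α′-hydroxy ynone 19.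
4. 19 ⇐ Weinreb amide 6 (C1, C8–C10, C14 from (R)-citramalic acid) + Z-enyne 16 (C6 by Sharpless kinetic resolution; 4Z alkene by Red-Al/I2, then Negishi alkynylation).
5. Ring order: furanone, then lactone (as butenolide), then the nine-membered ring.

Key step: step 17

Remark: germacrane numbering is used (C1 furanone carbonyl, C2=C3, C4=C5, C6/C7 lactone carbons, C8 carbinol, C10 quaternary, C11=C13 methylene, C12 lactone carbonyl); the SMILES is read as 6R,7R,8S,10R with a 4Z alkene and a Z (angelate) ester; carbon building blocks are numbered, other atom-adding reagents are given by name and SMILES.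

## Route

Step 1
Reactants: 1 (R)-citramalic acid
Product: 2 (R)-2-(2,2,4-trimethyl-5-oxo-1,3-dioxolan-4-yl)acetic acid
Conditions: 2,2-dimethoxypropane, TsOH·H2O (cat.), rt
Reagents that add atoms: 2,2-dimethoxypropane, COC(C)(C)OC
Why: Acid-catalysed transacetalisation forms the 1,3-dioxolan-4-one from the α-hydroxy acid unit only, leaving the CH2CO2H group free; the stereocenter (future C10) is not touched.

Step 2
Reactants: 2 (R)-2-(2,2,4-trimethyl-5-oxo-1,3-dioxolan-4-yl)acetic acid
Product: 4 (R)-3-hydroxy-3-methyldihydrofuran-2(3H)-one, via hydroxyethyl dioxolanone 3 (not isolated)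
Conditions: BH3·SMe2, THF, 0 °C to rt; MeOH; then TsOH (cat.), CH2Cl2, rt
Reagents that add atoms: none
Why: Borane reduces the free carboxylic acid chemoselectively in the presence of the dioxolanone, and acid then triggers translactonisation with loss of acetone (the malic-acid-type sequence), leaving the tertiary stereocenter unchanged.

Step 3
Reactants: 4 (R)-3-hydroxy-3-methyldihydrofuran-2(3H)-one
Product: 5 (R)-2,4-dihydroxy-N-methoxy-N,2-dimethylbutanamide
Conditions: MeNHOMe·HCl, iPrMgCl, THF, −20 to 0 °C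
Reagents that add atoms: N,O-dimethylhydroxylamine hydrochloride, CNOC.Cl
Why: Weinreb aminolysis of the lactone with the chloromagnesium amide opens the ring to the hydroxy amide without touching the stereocenter.

Step 4
Reactants: 5 (R)-2,4-dihydroxy-N-methoxy-N,2-dimethylbutanamide
Product: 6 (R)-4-[(tert-butyldimethylsilyl)oxy]-2-hydroxy-N-methoxy-N,2-dimethylbutanamide
Conditions: TBSCl, imidazole, CH2Cl2, 0 °C (crude 5 used directly)
Reagents that add atoms: tert-butyldimethylsilyl chloride, CC(C)(C)[Si](C)(C)Cl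
Why: Selective silylation of the primary hydroxyl (the tertiary one is unreactive under these conditions) also prevents relactonisation of the γ-hydroxy amide.

Step 5
Reactants: 7 (E)-but-2-enal (crotonaldehyde); 8 prop-1-ynylmagnesium bromide
Product: 9 rac-(E)-hept-2-en-5-yn-4-ol
Conditions: THF, −78 to 0 °C; then H2O
Reagents that add atoms: none
Why: Grignard 1,2-addition of the alkynyl nucleophile to the enal gives the racemic alkenyl alkynyl carbinol.

Step 6
Reactants: 9 rac-(E)-hept-2-en-5-yn-4-ol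
Product: 10 (S,E)-hept-2-en-5-yn-4-ol
Conditions: Ti(OiPr)4 (10 mol %), L-(+)-diisopropyl tartrate (15 mol %), t-BuOOH (0.6 equiv), 4 Å MS, CH2Cl2, −20 °C
Reagents that add atoms: none
Why: Sharpless kinetic resolution of a secondary (E)-allylic alcohol: with L-(+)-tartrate the R enantiomer is epoxidised fast, so the S alcohol, whose carbinol carbon becomes C6, should be recovered in high ee (at most half of the material) at about 55–60% conversion.

Step 7
Reactants: 10 (S,E)-hept-2-en-5-yn-4-ol
Product: 12 (2E,4S,5Z)-6-iodohepta-2,5-dien-4-ol, via cyclic vinylalanate 11 (not isolated)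
Conditions: NaAlH2(OCH2CH2OMe)2 (Red-Al), THF, 0 °C to rt; then EtOAc; then I2, −78 to 0 °C
Reagents that add atoms: iodine, [I][I]
Why: Alkoxide-directed trans-hydroalumination of the propargylic alkyne puts aluminium on the distal carbon, and iodinolysis with retention gives the Z vinyl iodide, which fixes C6 and the future C3 cis on C4=C5; the E-alkene and the stereocenter are not touched.

Step 8
Reactants: 12 (2E,4S,5Z)-6-iodohepta-2,5-dien-4-ol
Product: 13 triethyl{[(2E,4S,5Z)-6-iodohepta-2,5-dien-4-yl]oxy}silane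
Conditions: Et3SiCl, imidazole, CH2Cl2, 0 °C
Reagents that add atoms: chlorotriethylsilane, CC[Si](CC)(CC)Cl
Why: Standard silylation of the secondary alcohol; triethylsilyl is chosen because it can later be removed in the presence of the primary tert-butyldimethylsilyl ether.

Step 9
Reactants: 13 triethyl{[(2E,4S,5Z)-6-iodohepta-2,5-dien-4-yl]oxy}silane; 14 ethynylmagnesium bromide
Product: 16 triethyl{[(2E,4S,5Z)-6-methylocta-2,5-dien-7-yn-4-yl]oxy}silane, via ethynylzinc bromide 15 (not isolated)
Conditions: 14, ZnBr2, THF, 0 °C; then 13, Pd(PPh3)4 (5 mol %), THF, rt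
Reagents that add atoms: none
Why: Negishi alkynylation (Pd-catalysed coupling of an alkynylzinc with a vinyl iodide) proceeds with retention of the Z geometry and delivers the terminal enyne without a silyl-alkyne detour.

Step 10
Reactants: 16 triethyl{[(2E,4S,5Z)-6-methylocta-2,5-dien-7-yn-4-yl]oxy}silane; 6 (R)-4-[(tert-butyldimethylsilyl)oxy]-2-hydroxy-N-methoxy-N,2-dimethylbutanamide
Product: 19 (3R,7Z,9S,10E)-1-[(tert-butyldimethylsilyl)oxy]-3-hydroxy-3,7-dimethyl-9-[(triethylsilyl)oxy]dodeca-7,10-dien-5-yn-4-one, via lithium alkoxide 17 (not isolated), via lithium acetylide 18 (not isolated)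
Conditions: 6, LiN(SiMe3)2 (1.0 equiv), THF, −78 °C; 16, n-BuLi, THF, −78 °C; combine, −78 to −20 °C; then H2O
Reagents that add atoms: none
Why: Weinreb ketone synthesis: the lithium acetylide adds once to the N-methoxy-N-methylamide (chelated tetrahedral intermediate), the tertiary hydroxyl being held as its lithium alkoxide, to give the α′-hydroxy ynone with C10 and C6 unchanged.

Step 11
Reactants: 19 (3R,7Z,9S,10E)-1-[(tert-butyldimethylsilyl)oxy]-3-hydroxy-3,7-dimethyl-9-[(triethylsilyl)oxy]dodeca-7,10-dien-5-yn-4-one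
Product: 20 (R)-2-{2-[(tert-butyldimethylsilyl)oxy]ethyl}-2-methyl-5-{(2Z,4S,5E)-4-[(triethylsilyl)oxy]hepta-2,5-dien-2-yl}furan-3(2H)-one
Conditions: Ph3PAuNTf2 (5 mol %), CH2Cl2, rt
Reagents that add atoms: none
Why: Gold-catalysed 5-endo-dig hydroalkoxylation (cycloisomerisation) of an α′-hydroxy ynone: the free C10 hydroxyl adds to C3 of the π-activated ynone and protodeauration gives the 3(2H)-furanone ring, the only other oxygen within reach (O6) being blocked as its silyl ether.

Step 12
Reactants: 20 (R)-2-{2-[(tert-butyldimethylsilyl)oxy]ethyl}-2-methyl-5-{(2Z,4S,5E)-4-[(triethylsilyl)oxy]hepta-2,5-dien-2-yl}furan-3(2H)-one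
Product: 21 (R)-2-{2-[(tert-butyldimethylsilyl)oxy]ethyl}-5-[(2Z,4S,5E)-4-hydroxyhepta-2,5-dien-2-yl]-2-methylfuran-3(2H)-one
Conditions: HF·pyridine, pyridine, THF, 0 °C
Reagents that add atoms: none
Why: Selective desilylation: buffered HF·pyridine removes the secondary triethylsilyl ether far faster than the primary tert-butyldimethylsilyl ether, and the near-neutral medium avoids acid-promoted addition of the freed C6 hydroxyl to C3.

Step 13
Reactants: 21 (R)-2-{2-[(tert-butyldimethylsilyl)oxy]ethyl}-5-[(2Z,4S,5E)-4-hydroxyhepta-2,5-dien-2-yl]-2-methylfuran-3(2H)-one; 22 2-(bromomethyl)acrylic acid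
Product: 23 (2Z,4S,5E)-2-[(R)-5-{2-[(tert-butyldimethylsilyl)oxy]ethyl}-5-methyl-4-oxo-4,5-dihydrofuran-2-yl]hepta-2,5-dien-4-yl 2-(bromomethyl)acrylate
Conditions: N,N′-diisopropylcarbodiimide, DMAP (5 mol %), CH2Cl2, −20 to 0 °C
Reagents that add atoms: none
Why: Steglich esterification with retention at C6; low temperature and only catalytic DMAP limit SN2′ attack of the nucleophilic catalyst on the allylic bromide.

Step 14
Reactants: 23 (2Z,4S,5E)-2-[(R)-5-{2-[(tert-butyldimethylsilyl)oxy]ethyl}-5-methyl-4-oxo-4,5-dihydrofuran-2-yl]hepta-2,5-dien-4-yl 2-(bromomethyl)acrylate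
Product: 24 (R)-5-{(Z)-1-[(R)-4-(bromomethyl)-5-oxo-2,5-dihydrofuran-2-yl]prop-1-en-2-yl}-2-{2-[(tert-butyldimethylsilyl)oxy]ethyl}-2-methylfuran-3(2H)-one
Conditions: second-generation Hoveyda–Grubbs catalyst, (H2IMes)Cl2Ru=CH(C6H4-2-OiPr) (10 mol %), toluene (5 mM), 60 °C, N2 sparge
Reagents that add atoms: none
Why: Ring-closing metathesis of an allylic 2-substituted acrylate: the catalyst loads on the propenyl group and closes onto the 1,1-disubstituted acrylate with loss of propene, forming the lactone ring as a C7=C11 butenolide, while the conjugated C4=C5 and furanone C2=C3 bonds are inert and the neutral medium keeps the now acidic C6–H from epimerising.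

Step 15
Reactants: 24 (R)-5-{(Z)-1-[(R)-4-(bromomethyl)-5-oxo-2,5-dihydrofuran-2-yl]prop-1-en-2-yl}-2-{2-[(tert-butyldimethylsilyl)oxy]ethyl}-2-methylfuran-3(2H)-one
Product: 25 (R)-5-{(Z)-1-[(R)-4-(bromomethyl)-5-oxo-2,5-dihydrofuran-2-yl]prop-1-en-2-yl}-2-(2-hydroxyethyl)-2-methylfuran-3(2H)-one
Conditions: HF (48% aq.), MeCN, 0 °C
Reagents that add atoms: none
Why: Acidic fluoride desilylation of the primary silyl ether; no base is present, so the allylic bromide and the epimerisable butenolide C6 survive.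

Step 16
Reactants: 25 (R)-5-{(Z)-1-[(R)-4-(bromomethyl)-5-oxo-2,5-dihydrofuran-2-yl]prop-1-en-2-yl}-2-(2-hydroxyethyl)-2-methylfuran-3(2H)-one
Product: 26 2-[(R)-5-{(Z)-1-[(R)-4-(bromomethyl)-5-oxo-2,5-dihydrofuran-2-yl]prop-1-en-2-yl}-2-methyl-3-oxo-2,3-dihydrofuran-2-yl]acetaldehyde
Conditions: Dess–Martin periodinane, CH2Cl2, 0 °C to rt
Reagents that add atoms: none
Why: Dess–Martin oxidation under neutral conditions gives the aldehyde without β-elimination of the furanone oxygen from C10 or epimerisation at C6; the aldehyde is used at once.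

Step 17
Reactants: 26 2-[(R)-5-{(Z)-1-[(R)-4-(bromomethyl)-5-oxo-2,5-dihydrofuran-2-yl]prop-1-en-2-yl}-2-methyl-3-oxo-2,3-dihydrofuran-2-yl]acetaldehyde
Product: 28 8-O-deangeloyl-lychnopholide [(6R,7R,8S,10R)-8-hydroxy-1-oxo-3,10-epoxygermacra-2,4Z,11(13)-trien-6,12-olide], via allylchromium dichloride 27 (not isolated)
Conditions: CrCl2 (8 equiv), THF, rt; 26 added over 8 h by syringe pump (final 2 mM); then H2O
Reagents that add atoms: none
Why: Proposed new method: CrCl2 reduces the allylic C13–Br bond of 26 by two one-electron transfers to the allylchromium 27 (trivalent chromium), which adds through its γ-carbon C7 to the C8 aldehyde in a six-membered chair (Cr–O8–C8···C7–C11–C13), moving the double bond to C11=C13 so that the butenolide becomes the α-methylene-γ-butyrolactone and C8 carries the free hydroxyl. The closest known reaction types are the intermolecular Barbier and Nozaki–Hiyama–Kishi allylations of aldehydes with 3-(bromomethyl)furan-2(5H)-ones and the CrCl2-mediated intramolecular allylation that closes ten-membered germacranolide rings from acyclic 2-(bromomethyl)acrylates; the intramolecular use of a bromomethyl butenolide to close a medium ring is the new element. The nine-membered oxacycle (and with it the ten-membered carbocycle) closes by 9-exo-trig attack on the aldehyde with SE2′ regiochemistry at the allyl metal, attack through C13 being excluded because it would need an eleven-membered ring and gives up the chair. C7 is controlled by C6: the aldehyde reaches the butenolide face opposite the C5 substituent, the mode that gives the trans-fused 6,7-lactone, and C8 is controlled by the chair, in which C9 is equatorial and points away from the lactone ring, so that the triad O6/C11/O8 comes out all-syn (7R,8S). The selectivities needed are γ over α attack, anti over syn facial delivery and ring closure over dimerisation or reductive opening of the lactone; they are secured by the closed transition state, by the ring-fixed E-type geometry of C7=C11 (no allyl E/Z scrambling), by the rigid Z-C4=C5–furanone linker, whose C5···C9 span of about 4 Å fits only the anti chair, and by slow addition at about 2 mM. C10 and the 4Z alkene are not involved.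

Step 18
Reactants: 28 8-O-deangeloyl-lychnopholide; 29 angelic acid
Product: 31 lychnopholide, via mixed anhydride 30 (not isolated)
Conditions: 29, 2,4,6-Cl3C6H2COCl, Et3N, toluene, rt; then 28, toluene, 80 °C
Reagents that add atoms: none
Why: Yamaguchi-type acylation through the preformed 2,4,6-trichlorobenzoyl mixed anhydride without DMAP: the C8 hydroxyl attacks the less hindered angeloyl carbonyl and the Z geometry of the angelate is kept (no isomerisation to the tiglate), with no change at any stereocenter.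

## Compound list

1 | (R)-citramalic acid [(2R)-2-hydroxy-2-methylbutanedioic acid] | OC(=O)[C@@](C)(CC(=O)O)O | starting material
2 | (R)-2-(2,2,4-trimethyl-5-oxo-1,3-dioxolan-4-yl)acetic acid | OC(=O)C[C@@]1(C)OC(C)(C)OC1=O | intermediate
3 | (R)-5-(2-hydroxyethyl)-2,2,5-trimethyl-1,3-dioxolan-4-one (not isolated) | OCC[C@@]1(C)OC(C)(C)OC1=O | intermediate
4 | (R)-3-hydroxy-3-methyldihydrofuran-2(3H)-one | O=C1OCC[C@@]1(C)O | intermediate
5 | (R)-2,4-dihydroxy-N-methoxy-N,2-dimethylbutanamide | CON(C)C(=O)[C@@](C)(CCO)O | intermediate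
6 | (R)-4-[(tert-butyldimethylsilyl)oxy]-2-hydroxy-N-methoxy-N,2-dimethylbutanamide | CON(C)C(=O)[C@@](C)(CCO[Si](C)(C)C(C)(C)C)O | intermediate
7 | (E)-but-2-enal (crotonaldehyde) | C/C=C/C=O | starting material
8 | prop-1-ynylmagnesium bromide | CC#C[Mg]Br | starting material
9 | rac-(E)-hept-2-en-5-yn-4-ol | C/C=C/C(O)C#CC | intermediate
10 | (S,E)-hept-2-en-5-yn-4-ol | C/C=C/[C@H](O)C#CC | intermediate
11 | cyclic vinylalanate of 10, sodium salt (five-membered O–Al–C ring, Al on the distal alkene carbon; not isolated) | C/C=C/[C@@H]1O[Al-](OCCOC)(OCCOC)C(C)=C1.[Na+] | intermediate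
12 | (2E,4S,5Z)-6-iodohepta-2,5-dien-4-ol | C/C=C/[C@H](O)/C=C(/C)I | intermediate
13 | triethyl{[(2E,4S,5Z)-6-iodohepta-2,5-dien-4-yl]oxy}silane | C/C=C/[C@H](O[Si](CC)(CC)CC)/C=C(/C)I | intermediate
14 | ethynylmagnesium bromide | C#C[Mg]Br | starting material
15 | ethynylzinc bromide (not isolated) | C#C[Zn]Br | intermediate
16 | triethyl{[(2E,4S,5Z)-6-methylocta-2,5-dien-7-yn-4-yl]oxy}silane | C/C=C/[C@H](O[Si](CC)(CC)CC)/C=C(/C)C#C | intermediate
17 | lithium alkoxide of 6 (not isolated) | CON(C)C(=O)[C@@](C)(CCO[Si](C)(C)C(C)(C)C)O[Li] | intermediate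
18 | lithium acetylide of 16 (not isolated) | C/C=C/[C@H](O[Si](CC)(CC)CC)/C=C(/C)C#C[Li] | intermediate
19 | (3R,7Z,9S,10E)-1-[(tert-butyldimethylsilyl)oxy]-3-hydroxy-3,7-dimethyl-9-[(triethylsilyl)oxy]dodeca-7,10-dien-5-yn-4-one | C/C=C/[C@H](O[Si](CC)(CC)CC)/C=C(/C)C#CC(=O)[C@@](C)(CCO[Si](C)(C)C(C)(C)C)O | intermediate
20 | (R)-2-{2-[(tert-butyldimethylsilyl)oxy]ethyl}-2-methyl-5-{(2Z,4S,5E)-4-[(triethylsilyl)oxy]hepta-2,5-dien-2-yl}furan-3(2H)-one | C/C=C/[C@H](O[Si](CC)(CC)CC)/C=C(/C)C1=CC(=O)[C@@](C)(CCO[Si](C)(C)C(C)(C)C)O1 | intermediate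
21 | (R)-2-{2-[(tert-butyldimethylsilyl)oxy]ethyl}-5-[(2Z,4S,5E)-4-hydroxyhepta-2,5-dien-2-yl]-2-methylfuran-3(2H)-one | C/C=C/[C@H](O)/C=C(/C)C1=CC(=O)[C@@](C)(CCO[Si](C)(C)C(C)(C)C)O1 | intermediate
22 | 2-(bromomethyl)acrylic acid | C=C(CBr)C(=O)O | starting material
23 | (2Z,4S,5E)-2-[(R)-5-{2-[(tert-butyldimethylsilyl)oxy]ethyl}-5-methyl-4-oxo-4,5-dihydrofuran-2-yl]hepta-2,5-dien-4-yl 2-(bromomethyl)acrylate | C/C=C/[C@H](OC(=O)C(=C)CBr)/C=C(/C)C1=CC(=O)[C@@](C)(CCO[Si](C)(C)C(C)(C)C)O1 | intermediate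
24 | (R)-5-{(Z)-1-[(R)-4-(bromomethyl)-5-oxo-2,5-dihydrofuran-2-yl]prop-1-en-2-yl}-2-{2-[(tert-butyldimethylsilyl)oxy]ethyl}-2-methylfuran-3(2H)-one | BrCC1=C[C@H](OC1=O)/C=C(/C)C2=CC(=O)[C@@](C)(CCO[Si](C)(C)C(C)(C)C)O2 | intermediate
25 | (R)-5-{(Z)-1-[(R)-4-(bromomethyl)-5-oxo-2,5-dihydrofuran-2-yl]prop-1-en-2-yl}-2-(2-hydroxyethyl)-2-methylfuran-3(2H)-one | BrCC1=C[C@H](OC1=O)/C=C(/C)C2=CC(=O)[C@@](C)(CCO)O2 | intermediate
26 | 2-[(R)-5-{(Z)-1-[(R)-4-(bromomethyl)-5-oxo-2,5-dihydrofuran-2-yl]prop-1-en-2-yl}-2-methyl-3-oxo-2,3-dihydrofuran-2-yl]acetaldehyde | BrCC1=C[C@H](OC1=O)/C=C(/C)C2=CC(=O)[C@@](C)(CC=O)O2 | intermediate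
27 | allylchromium dichloride from 26 (CrCl2 on C13; not isolated) | Cl[Cr](Cl)CC1=C[C@H](OC1=O)/C=C(/C)C2=CC(=O)[C@@](C)(CC=O)O2 | intermediate
28 | 8-O-deangeloyl-lychnopholide [(6R,7R,8S,10R)-8-hydroxy-1-oxo-3,10-epoxygermacra-2,4Z,11(13)-trien-6,12-olide] | C=C1C(=O)O[C@@H]2/C=C(/C)C3=CC(=O)[C@@](C)(C[C@H](O)[C@@H]12)O3 | intermediate
29 | angelic acid [(Z)-2-methylbut-2-enoic acid] | C/C=C(/C)C(=O)O | starting material
30 | angelic 2,4,6-trichlorobenzoic anhydride (not isolated) | C/C=C(/C)C(=O)OC(=O)c1c(Cl)cc(Cl)cc1Cl | intermediate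
31 | lychnopholide [(6R,7R,8S,10R)-8-angeloyloxy-1-oxo-3,10-epoxygermacra-2,4Z,11(13)-trien-6,12-olide] | C=C1C(=O)O[C@@H]2/C=C(/C)C3=CC(=O)[C@@](C)(C[C@H](OC(=O)/C(C)=C\C)[C@@H]12)O3 | target

## Step count and risks

Total: 18 steps. Longest linear sequence: 14 steps (steps 5–18, from crotonaldehyde).

Steps most likely to fail:

1. Step 17 (Proposed new method). What may go wrong: delivery of the aldehyde to the wrong butenolide face (cis-fused lactone, wrong C7/C8), or dimerisation and reductive 1,4-opening of the lactone by the allylchromium outrunning the slow medium-ring closure. Fallback, setting out from 6 and returning at 28: the C7–C8 bond is made intermolecularly and the same nine-membered ring is closed last at C4=C5 by ring-closing metathesis. 6 is acylated with the lithium acetylide of commercial 2-methylbut-1-en-3-yne to give hydroxy ynone F1. F1 is cyclised (Ph3PAuNTf2) to isopropenyl furanone F2, desilylated (aq. HF, MeCN) to alcohol F3 and oxidised (Dess–Martin periodinane) to aldehyde F4. In parallel, commercial racemic (E)-hexa-1,4-dien-3-ol is resolved by Sharpless kinetic resolution with D-(−)-diisopropyl tartrate to leave (S)-dienol F5. F5 is esterified with 22 to acrylate F6 and ring-closed through its terminal vinyl group to bromolactone F7. Zinc-mediated Barbier allylation of F4 with F7 (Zn, aq. NH4Cl/THF) is a known reaction of 3-(bromomethyl)butenolides; it runs through the same chair anti to the C6 substituent, with no ring constraint, and gives diene F8 with the C6–C7–C8 triad set. Ring-closing metathesis of F8 (second-generation Hoveyda–Grubbs catalyst, toluene, 80 °C; isopropenyl plus propenyl, loss of propene) forms the trisubstituted 4Z alkene and delivers 28.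

2. Step 14. What may go wrong: loss of the catalyst to the allylic C–Br bond, or thermal decomposition of the bromide, before the slow closure onto the 1,1-disubstituted acrylate. Fallback, setting out from 23 and returning at 24: C13 is carried through the metathesis as an acetate. CsOAc (DMF, rt) converts 23 into acetate ester F9 (SN2 and SN2′ displacement give the same product). Ring-closing metathesis gives acetoxymethyl butenolide F10. Lipase-mediated deacetylation (Candida antarctica lipase B, pH 7 buffer/MTBE, neutral so that C6 is safe) gives hydroxymethyl butenolide F11. Appel bromination (CBr4, PPh3, CH2Cl2, 0 °C) then gives 24.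

3. Step 11. What may go wrong: competing 5-exo attack of the C6 silyl ether oxygen on the gold-activated alkyne (furan formation with loss of the silyl group), or gold-induced Z-to-E isomerisation of C4=C5. Fallback, setting out from 19 and returning at 20: a metal-free two-stage cyclisation. Conjugate addition of Et2NH (EtOH, rt) gives enaminone F12 (E expected; its geometry is of no consequence). In AcOH/NaOAc-buffered aqueous THF the tertiary hydroxyl then displaces the amine at C3 by addition–elimination to give 20.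

## Further compounds

F1 | step 17 | (R)-8-[(tert-butyldimethylsilyl)oxy]-6-hydroxy-2,6-dimethyloct-1-en-3-yn-5-one | C=C(C)C#CC(=O)[C@@](C)(CCO[Si](C)(C)C(C)(C)C)O
F2 | step 17 | (R)-2-{2-[(tert-butyldimethylsilyl)oxy]ethyl}-2-methyl-5-(prop-1-en-2-yl)furan-3(2H)-one | C=C(C)C1=CC(=O)[C@@](C)(CCO[Si](C)(C)C(C)(C)C)O1
F3 | step 17 | (R)-2-(2-hydroxyethyl)-2-methyl-5-(prop-1-en-2-yl)furan-3(2H)-one | C=C(C)C1=CC(=O)[C@@](C)(CCO)O1
F4 | step 17 | 2-[(R)-2-methyl-3-oxo-5-(prop-1-en-2-yl)-2,3-dihydrofuran-2-yl]acetaldehyde | C=C(C)C1=CC(=O)[C@@](C)(CC=O)O1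
F5 | step 17 | (S,E)-hexa-1,4-dien-3-ol | C=C[C@H](O)/C=C/C
F6 | step 17 | (S,E)-hexa-1,4-dien-3-yl 2-(bromomethyl)acrylate | C=C[C@H](OC(=O)C(=C)CBr)/C=C/C
F7 | step 17 | (R)-3-(bromomethyl)-5-[(E)-prop-1-en-1-yl]furan-2(5H)-one | BrCC1=C[C@H](OC1=O)/C=C/C
F8 | step 17 | (R)-2-{(S)-2-hydroxy-2-[(2R,3R)-4-methylidene-5-oxo-2-((E)-prop-1-en-1-yl)oxolan-3-yl]ethyl}-2-methyl-5-(prop-1-en-2-yl)furan-3(2H)-one | C=C1C(=O)O[C@H](/C=C/C)[C@H]1[C@@H](O)C[C@@]2(C)OC(=CC2=O)C(C)=C
F9 | step 14 | (2Z,4S,5E)-2-[(R)-5-{2-[(tert-butyldimethylsilyl)oxy]ethyl}-5-methyl-4-oxo-4,5-dihydrofuran-2-yl]hepta-2,5-dien-4-yl 2-(acetoxymethyl)acrylate | C/C=C/[C@H](OC(=O)C(=C)COC(C)=O)/C=C(/C)C1=CC(=O)[C@@](C)(CCO[Si](C)(C)C(C)(C)C)O1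
F10 | step 14 | {(R)-5-[(Z)-2-((R)-5-{2-[(tert-butyldimethylsilyl)oxy]ethyl}-5-methyl-4-oxo-4,5-dihydrofuran-2-yl)prop-1-en-1-yl]-2-oxo-2,5-dihydrofuran-3-yl}methyl acetate | CC(=O)OCC1=C[C@H](OC1=O)/C=C(/C)C2=CC(=O)[C@@](C)(CCO[Si](C)(C)C(C)(C)C)O2
F11 | step 14 | (R)-2-{2-[(tert-butyldimethylsilyl)oxy]ethyl}-5-{(Z)-1-[(R)-4-(hydroxymethyl)-5-oxo-2,5-dihydrofuran-2-yl]prop-1-en-2-yl}-2-methylfuran-3(2H)-one | OCC1=C[C@H](OC1=O)/C=C(/C)C2=CC(=O)[C@@](C)(CCO[Si](C)(C)C(C)(C)C)O2
F12 | step 11 | (3R,5E,7Z,9S,10E)-1-[(tert-butyldimethylsilyl)oxy]-6-(diethylamino)-3-hydroxy-3,7-dimethyl-9-[(triethylsilyl)oxy]dodeca-5,7,10-trien-4-one | C/C=C/[C@H](O[Si](CC)(CC)CC)/C=C(/C)\C(N(CC)CC)=C/C(=O)[C@@](C)(CCO[Si](C)(C)C(C)(C)C)O
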